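## Retrosynthetic overview

1. Target ⇐ its bis‑MOM ether ⇐ oxepine ring opened at the diaryl ether bond (last ring, closed by intramolecular Pd‑catalysed C–O coupling of a ring A phenol onto a ring B aryl chloride).
2. Ring B–C(enol ether) bond ⇐ Suzuki coupling of a ring B boronate with the ketene acetal triflate of a tricyclic δ‑lactone.
3. δ‑Lactone (the future pyran ring) ⇐ intramolecular aldol condensation of a ring A arylacetate ester onto the cyclobutanone of a bicyclo[3.2.0]heptane ketol, then conjugate reduction; this ring closure joins the two main fragments.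
4. Ketol (cyclopentane ring, two stereocentres) ⇐ intramolecular aldol addition of a cyclobutanone/methyl ketone made from (+)‑nopinone by Baeyer–Villiger ring opening; the chiral pool fixes the absolute configuration.
5. Ring order: cyclobutane (from nopinone) → cyclopentane (aldol) → pyranone/pyran (aldol condensation) → oxepine (C–O coupling); the arenes come from 5‑bromo‑2,4‑dihydroxybenzaldehyde and 4‑bromo‑3‑chlorophenol.

Assumption: (1R,5S)‑(+)‑nopinone, 5‑bromo‑2,4‑dihydroxybenzaldehyde and 4‑bromo‑3‑chlorophenol are taken as purchasable starting materials.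

Abbreviations in names: ArA = 4‑(methoxymethoxy)‑5‑(3‑methylbut‑2‑en‑1‑yl)‑2‑{[2‑(trimethylsilyl)ethoxy]methoxy}phenyl (protected ring A). Tricyclic core = 7‑oxatricyclo[4.3.1.0^{3,10}]decane: C1 cyclobutane CH, C2 CMe2, C3 cyclobutane/cyclopentane fusion CH, C4/C5 CH2, C6 C(CH3)–O, O7, C8, C9, C10 the CH shared by all three rings.

## Route

Step 1
Reactants: 1 (1R,5S)‑6,6‑dimethylbicyclo[3.1.1]heptan‑2‑one, (+)‑nopinone
Product: 2 (1R,6S)‑7,7‑dimethyl‑2‑oxabicyclo[4.1.1]octan‑3‑one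
Conditions: mCPBA, CH2Cl2, 0 °C → rt
Reagents that add atoms: 3‑chloroperoxybenzoic acid, OOC(=O)c1cccc(Cl)c1
Why: Baeyer–Villiger oxidation in which the more substituted bridgehead carbon migrates with retention, so both stereocentres of 1 are carried over and the future ring‑fusion carbon C3 (S) is already in place.

Step 2
Reactants: 2 (1R,6S)‑7,7‑dimethyl‑2‑oxabicyclo[4.1.1]octan‑3‑one
Product: 3 3‑[(1S,3R)‑3‑hydroxy‑2,2‑dimethylcyclobutyl]‑N‑methoxy‑N‑methylpropanamide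
Conditions: MeNH(OMe)·HCl, i‑PrMgCl, THF, −20 → 0 °C; dilute HCl quench
Reagents that add atoms: N,O‑dimethylhydroxylamine hydrochloride, CNOC.Cl
Why: Weinreb aminolysis of the seven‑membered lactone by the chloromagnesium amide opens the ring without touching a stereocentre.

Step 3
Reactants: 3 3‑[(1S,3R)‑3‑hydroxy‑2,2‑dimethylcyclobutyl]‑N‑methoxy‑N‑methylpropanamide
Product: 4 4‑[(1S,3R)‑3‑hydroxy‑2,2‑dimethylcyclobutyl]butan‑2‑one
Conditions: MeMgBr (3 equiv), THF, 0 °C; dilute HCl quench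
Reagents that add atoms: methylmagnesium bromide, C[Mg]Br
Why: Weinreb ketone synthesis, in which the chelated tetrahedral adduct stops the addition at the methyl ketone while one equivalent of Grignard reagent is spent on the free hydroxyl.

Step 4
Reactants: 4 4‑[(1S,3R)‑3‑hydroxy‑2,2‑dimethylcyclobutyl]butan‑2‑one
Product: 5 (3S)‑2,2‑dimethyl‑3‑(3‑oxobutyl)cyclobutan‑1‑one
Conditions: Dess–Martin periodinane, CH2Cl2, rt
Reagents that add atoms: none
Why: Dess–Martin oxidation of the secondary cyclobutanol under neutral conditions gives the cyclobutanone, and the only stereocentre is β to both carbonyls and cannot epimerise.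

Step 5
Reactants: 5 (3S)‑2,2‑dimethyl‑3‑(3‑oxobutyl)cyclobutan‑1‑one
Product: 6 (1S,4R,5S)‑4‑hydroxy‑4,7,7‑trimethylbicyclo[3.2.0]heptan‑6‑one
Conditions: KOt‑Bu (0.2 equiv), t‑BuOH/THF, 0 °C → rt, 0.02 M
Reagents that add atoms: none
Why: Intramolecular aldol addition in which only the cyclobutanone enolate (its single α‑CH2) can reach the side‑chain ketone through an unstrained five‑membered ring, the cis ring fusion (C5) being forced and the reversible conditions placing the new tertiary OH (C4) on the concave face hydrogen‑bonded to the carbonyl, while dehydration is blocked because it would give a strained alkylidenecyclobutanone.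

Step 6
Reactants: 7 5‑bromo‑2,4‑dihydroxybenzaldehyde
Product: 8 5‑bromo‑2‑hydroxy‑4‑(methoxymethoxy)benzaldehyde
Conditions: MOMCl (1.1 equiv), K2CO3, acetone, 0 °C → rt
Reagents that add atoms: chloromethyl methyl ether, COCCl
Why: Williamson‑type O‑alkylation selective for the 4‑OH, which is more acidic and not locked in the hydrogen bond to the aldehyde.

Step 7
Reactants: 8 5‑bromo‑2‑hydroxy‑4‑(methoxymethoxy)benzaldehyde
Product: 9 5‑bromo‑4‑(methoxymethoxy)‑2‑{[2‑(trimethylsilyl)ethoxy]methoxy}benzaldehyde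
Conditions: NaH, DMF, 0 °C; SEMCl, 0 °C → rt
Reagents that add atoms: 2‑(trimethylsilyl)ethoxymethyl chloride, C[Si](C)(C)CCOCCl
Why: O‑alkylation of the fully deprotonated chelated phenol gives an SEM ether that is orthogonal to MOM and stable to all later basic and reducing steps.

Step 8
Reactants: 9 5‑bromo‑4‑(methoxymethoxy)‑2‑{[2‑(trimethylsilyl)ethoxy]methoxy}benzaldehyde
Product: 10 2‑[5‑bromo‑4‑(methoxymethoxy)‑2‑{[2‑(trimethylsilyl)ethoxy]methoxy}phenyl]acetonitrile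
Conditions: TosMIC, KOt‑Bu, DME, −40 °C; then MeOH, reflux
Reagents that add atoms: p‑toluenesulfonylmethyl isocyanide, Cc1ccc(cc1)S(=O)(=O)C[N+]#[C-]
Why: van Leusen reductive cyanation, in which the TosMIC adduct cyclises to an oxazoline that opens and loses sulfinate and formate to give the one‑carbon‑homologated nitrile.

Step 9
Reactants: 10 2‑[5‑bromo‑4‑(methoxymethoxy)‑2‑{[2‑(trimethylsilyl)ethoxy]methoxy}phenyl]acetonitrile
Product: 11 2‑(ArA)acetonitrile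
Conditions: 3‑methylbut‑2‑enylzinc bromide (from prenyl bromide, Zn dust, LiCl, THF), Pd(OAc)2 (2 mol %), CPhos (4 mol %), THF, rt
Reagents that add atoms: 3‑methylbut‑2‑enylzinc bromide, CC(C)=CC[Zn]Br, made in the flask from 1‑bromo‑3‑methylbut‑2‑ene, CC(C)=CCBr
Why: Negishi coupling in which the bulky biarylphosphine makes reductive elimination faster than allyl transposition, so the linear prenyl group is installed, and the nitrile and acetals tolerate the organozinc.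

Step 10
Reactants: 11 2‑(ArA)acetonitrile
Product: 12 2‑(ArA)acetic acid
Conditions: KOH, EtOH/H2O, reflux; then dilute HCl to pH 4 at 0 °C
Reagents that add atoms: water, O; potassium hydroxide, [K+].[OH-]
Why: Base hydrolysis of the nitrile, to which the MOM and SEM acetals and the prenyl group are inert.

Step 11
Reactants: 6 (1S,4R,5S)‑4‑hydroxy‑4,7,7‑trimethylbicyclo[3.2.0]heptan‑6‑one; 12 2‑(ArA)acetic acid
Product: 14 (1S,2R,5S)‑2,6,6‑trimethyl‑7‑oxobicyclo[3.2.0]heptan‑2‑yl 2‑(ArA)acetate, via acid chloride 13 (not isolated)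
Conditions: 12, 1‑chloro‑N,N,2‑trimethylprop‑1‑en‑1‑amine, CH2Cl2, 0 °C; then 6, Et3N, DMAP (cat.), 0 °C → rt
Reagents that add atoms: none
Why: Acylation through the acid chloride and the arylketene it gives with Et3N, which esterifies even hindered tertiary alcohols, while the neutral chloroenamine spares the acetals and the base is too weak to trigger retro‑aldol of 6.

Step 12
Reactants: 14 (1S,2R,5S)‑2,6,6‑trimethyl‑7‑oxobicyclo[3.2.0]heptan‑2‑yl 2‑(ArA)acetate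
Product: 17 (3S,6R,10R)‑9‑(ArA)‑2,2,6‑trimethyl‑7‑oxatricyclo[4.3.1.0^{3,10}]dec‑1(9)‑en‑8‑one, via lithium aldolate 15 (not isolated), via tertiary acetate 16 (not isolated)
Conditions: LiN(SiMe3)2 (1.1 equiv), THF, −78 °C; Ac2O, −78 → 0 °C; DBU, rt
Reagents that add atoms: none
Why: Intramolecular aldol condensation in which the arylacetate enolate (the most acidic C–H), held on the concave face by the ester tether, adds to the strained cyclobutanone to close the six‑membered lactone, and the acetylated aldolate then eliminates by E1cB to the conjugated lactone.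

Step 13
Reactants: 17 (3S,6R,10R)‑9‑(ArA)‑2,2,6‑trimethyl‑7‑oxatricyclo[4.3.1.0^{3,10}]dec‑1(9)‑en‑8‑one
Product: 18 (1S,3S,6R,10R)‑9‑(ArA)‑2,2,6‑trimethyl‑7‑oxatricyclo[4.3.1.0^{3,10}]decan‑8‑one (mixture of C9 epimers)
Conditions: Mg turnings, MeOH, 0 °C → rt
Reagents that add atoms: none
Why: Dissolving‑metal conjugate reduction of the α‑aryl unsaturated lactone, in which the β‑carbon C1 can only be protonated from the convex face because the ring must stay cis‑fused (1S here is the same spatial arrangement as 1R in the target), and the C9 centre is removed again in step 14.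

Step 14
Reactants: 18 (1S,3S,6R,10R)‑9‑(ArA)‑2,2,6‑trimethyl‑7‑oxatricyclo[4.3.1.0^{3,10}]decan‑8‑one
Product: 20 (1R,3S,6R,10R)‑9‑(ArA)‑2,2,6‑trimethyl‑7‑oxatricyclo[4.3.1.0^{3,10}]dec‑8‑en‑8‑yl trifluoromethanesulfonate, via potassium enolate 19 (not isolated)
Conditions: KN(SiMe3)2, THF, −78 °C; PhNTf2, −78 → 0 °C; rapid filtration through Et3N‑deactivated silica
Reagents that add atoms: N‑phenylbis(trifluoromethanesulfonimide), O=S(=O)(N(c1ccccc1)S(=O)(=O)C(F)(F)F)C(F)(F)F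
Why: O‑triflation of the benzylic lactone enolate gives the ketene acetal triflate and fixes the C8=C9 double bond of the final enol ether.

Step 15
Reactants: 21 4‑bromo‑3‑chlorophenol
Product: 22 1‑bromo‑2‑chloro‑4‑(methoxymethoxy)benzene
Conditions: MOMCl, i‑Pr2NEt, CH2Cl2, 0 °C → rt
Reagents that add atoms: chloromethyl methyl ether, COCCl
Why: Standard MOM protection of the phenol.

Step 16
Reactants: 22 1‑bromo‑2‑chloro‑4‑(methoxymethoxy)benzene
Product: 23 2‑[2‑chloro‑4‑(methoxymethoxy)phenyl]‑4,4,5,5‑tetramethyl‑1,3,2‑dioxaborolane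
Conditions: B2pin2, PdCl2(dppf) (3 mol %), KOAc, 1,4‑dioxane, 85 °C
Reagents that add atoms: bis(pinacolato)diboron, CC1(C)OB(OC1(C)C)B1OC(C)(C)C(C)(C)O1
Why: Miyaura borylation, in which oxidative addition into C–Br is far faster than into C–Cl and acetate as base prevents biaryl coupling.

Step 17
Reactants: 20 (1R,3S,6R,10R)‑9‑(ArA)‑2,2,6‑trimethyl‑7‑oxatricyclo[4.3.1.0^{3,10}]dec‑8‑en‑8‑yl trifluoromethanesulfonate; 23 2‑[2‑chloro‑4‑(methoxymethoxy)phenyl]‑4,4,5,5‑tetramethyl‑1,3,2‑dioxaborolane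
Product: 24 (1R,3S,6R,10R)‑8‑[2‑chloro‑4‑(methoxymethoxy)phenyl]‑9‑(ArA)‑2,2,6‑trimethyl‑7‑oxatricyclo[4.3.1.0^{3,10}]dec‑8‑ene
Conditions: Pd(PPh3)4 (5 mol %), K3PO4 (aq), 1,4‑dioxane, 60 °C
Reagents that add atoms: none
Why: Suzuki–Miyaura coupling, in which the ketene acetal triflate undergoes oxidative addition readily while the aryl chloride is inert to the triphenylphosphine catalyst.

Step 18
Reactants: 24 (1R,3S,6R,10R)‑8‑[2‑chloro‑4‑(methoxymethoxy)phenyl]‑9‑(ArA)‑2,2,6‑trimethyl‑7‑oxatricyclo[4.3.1.0^{3,10}]dec‑8‑ene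
Product: 25 2‑{(1R,3S,6R,10R)‑8‑[2‑chloro‑4‑(methoxymethoxy)phenyl]‑2,2,6‑trimethyl‑7‑oxatricyclo[4.3.1.0^{3,10}]dec‑8‑en‑9‑yl}‑5‑(methoxymethoxy)‑4‑(3‑methylbut‑2‑en‑1‑yl)phenol
Conditions: Bu4NF, THF/DMPU, 60 °C
Reagents that add atoms: none
Why: Fluoride‑induced fragmentation of the aryl SEM ether frees only the ring A phenol next to the enol ether, and the MOM ethers, aryl chloride and prenyl group are untouched.

Step 19
Reactants: 25 2‑{(1R,3S,6R,10R)‑8‑[2‑chloro‑4‑(methoxymethoxy)phenyl]‑2,2,6‑trimethyl‑7‑oxatricyclo[4.3.1.0^{3,10}]dec‑8‑en‑9‑yl}‑5‑(methoxymethoxy)‑4‑(3‑methylbut‑2‑en‑1‑yl)phenol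
Product: 26 bis(methoxymethyl) ether of the target (dibenzo[b,f]oxepine closed; both phenols as OCH2OCH3; core 1R,3S,6R,10R)
Conditions: Pd(OAc)2 (5 mol %), t‑BuXPhos (10 mol %), K3PO4, toluene, 100 °C, 0.01 M
Reagents that add atoms: none
Why: Intramolecular Buchwald–Hartwig diaryl ether formation, in which the two aryl rings are held cis on the cyclic enol ether so the phenol and the C–Cl bond are within reach and the seven‑membered oxepine closes.

Step 20
Reactants: 26 bis(methoxymethyl) ether of the target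
Product: 27 CNP0185814.1: dibenzo[b,f]oxepine whose central C=C is the C8=C9 enol ether bond of the (1R,3S,6R,10R)‑2,2,6‑trimethyl‑7‑oxatricyclo[4.3.1.0^{3,10}]dec‑8‑ene unit; ring B (on C8) has OH para to C8; ring A (on C9) has OH para to C9 and a prenyl group ortho to that OH and para to the oxepine oxygen
Conditions: 3 M HCl (aq)/MeOH/THF, 40 °C
Reagents that add atoms: none
Why: Acid‑catalysed acetal exchange with methanol removes both MOM groups under conditions mild enough for the conjugated enol ether and the prenyl group.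

## Compound list

1 | (1R,5S)‑6,6‑dimethylbicyclo[3.1.1]heptan‑2‑one, (+)‑nopinone | O=C1CC[C@H]2C[C@@H]1C2(C)C | starting material
2 | (1R,6S)‑7,7‑dimethyl‑2‑oxabicyclo[4.1.1]octan‑3‑one | O=C1CC[C@H]2C[C@@H](O1)C2(C)C | intermediate
3 | 3‑[(1S,3R)‑3‑hydroxy‑2,2‑dimethylcyclobutyl]‑N‑methoxy‑N‑methylpropanamide | CON(C)C(=O)CC[C@H]1C[C@@H](O)C1(C)C | intermediate
4 | 4‑[(1S,3R)‑3‑hydroxy‑2,2‑dimethylcyclobutyl]butan‑2‑one | CC(=O)CC[C@H]1C[C@@H](O)C1(C)C | intermediate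
5 | (3S)‑2,2‑dimethyl‑3‑(3‑oxobutyl)cyclobutan‑1‑one | CC(=O)CC[C@H]1CC(=O)C1(C)C | intermediate
6 | (1S,4R,5S)‑4‑hydroxy‑4,7,7‑trimethylbicyclo[3.2.0]heptan‑6‑one | O=C1[C@H]2[C@H](CC[C@@]2(C)O)C1(C)C | intermediate
7 | 5‑bromo‑2,4‑dihydroxybenzaldehyde | O=Cc1cc(Br)c(O)cc1O | starting material
8 | 5‑bromo‑2‑hydroxy‑4‑(methoxymethoxy)benzaldehyde | O=Cc1cc(Br)c(OCOC)cc1O | intermediate
9 | 5‑bromo‑4‑(methoxymethoxy)‑2‑{[2‑(trimethylsilyl)ethoxy]methoxy}benzaldehyde | O=Cc1cc(Br)c(OCOC)cc1OCOCC[Si](C)(C)C | intermediate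
10 | 2‑[5‑bromo‑4‑(methoxymethoxy)‑2‑{[2‑(trimethylsilyl)ethoxy]methoxy}phenyl]acetonitrile | N#CCc1cc(Br)c(OCOC)cc1OCOCC[Si](C)(C)C | intermediate
11 | 2‑(ArA)acetonitrile | N#CCc1cc(CC=C(C)C)c(OCOC)cc1OCOCC[Si](C)(C)C | intermediate
12 | 2‑(ArA)acetic acid | OC(=O)Cc1cc(CC=C(C)C)c(OCOC)cc1OCOCC[Si](C)(C)C | intermediate
13 | 2‑(ArA)acetyl chloride | ClC(=O)Cc1cc(CC=C(C)C)c(OCOC)cc1OCOCC[Si](C)(C)C | intermediate (not isolated)
14 | (1S,2R,5S)‑2,6,6‑trimethyl‑7‑oxobicyclo[3.2.0]heptan‑2‑yl 2‑(ArA)acetate | O=C1[C@H]2[C@H](CC[C@@]2(C)OC(=O)Cc3cc(CC=C(C)C)c(OCOC)cc3OCOCC[Si](C)(C)C)C1(C)C | intermediate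
15 | lithium (1R,3S,6R,10R)‑9‑(ArA)‑2,2,6‑trimethyl‑8‑oxo‑7‑oxatricyclo[4.3.1.0^{3,10}]decan‑1‑olate (C9 epimers) | O=C1C(c4cc(CC=C(C)C)c(OCOC)cc4OCOCC[Si](C)(C)C)[C@]2([O-])[C@H]3[C@H](CC[C@@]3(C)O1)C2(C)C.[Li+] | intermediate (not isolated)
16 | (1R,3S,6R,10S)‑9‑(ArA)‑2,2,6‑trimethyl‑8‑oxo‑7‑oxatricyclo[4.3.1.0^{3,10}]decan‑1‑yl acetate (C9 epimers) | O=C1C(c4cc(CC=C(C)C)c(OCOC)cc4OCOCC[Si](C)(C)C)[C@]2(OC(C)=O)[C@H]3[C@H](CC[C@@]3(C)O1)C2(C)C | intermediate (not isolated)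
17 | (3S,6R,10R)‑9‑(ArA)‑2,2,6‑trimethyl‑7‑oxatricyclo[4.3.1.0^{3,10}]dec‑1(9)‑en‑8‑one | O=C1C(c4cc(CC=C(C)C)c(OCOC)cc4OCOCC[Si](C)(C)C)=C2[C@H]3[C@H](CC[C@@]3(C)O1)C2(C)C | intermediate
18 | (1S,3S,6R,10R)‑9‑(ArA)‑2,2,6‑trimethyl‑7‑oxatricyclo[4.3.1.0^{3,10}]decan‑8‑one (C9 epimers) | O=C1C(c4cc(CC=C(C)C)c(OCOC)cc4OCOCC[Si](C)(C)C)[C@@H]2[C@H]3[C@H](CC[C@@]3(C)O1)C2(C)C | intermediate
19 | potassium (1R,3S,6R,10R)‑9‑(ArA)‑2,2,6‑trimethyl‑7‑oxatricyclo[4.3.1.0^{3,10}]dec‑8‑en‑8‑olate | [K+].[O-]C1=C(c4cc(CC=C(C)C)c(OCOC)cc4OCOCC[Si](C)(C)C)[C@@H]2[C@H]3[C@H](CC[C@@]3(C)O1)C2(C)C | intermediate (not isolated)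
20 | (1R,3S,6R,10R)‑9‑(ArA)‑2,2,6‑trimethyl‑7‑oxatricyclo[4.3.1.0^{3,10}]dec‑8‑en‑8‑yl trifluoromethanesulfonate | FC(F)(F)S(=O)(=O)OC1=C(c4cc(CC=C(C)C)c(OCOC)cc4OCOCC[Si](C)(C)C)[C@@H]2[C@H]3[C@H](CC[C@@]3(C)O1)C2(C)C | intermediate
21 | 4‑bromo‑3‑chlorophenol | Oc1ccc(Br)c(Cl)c1 | starting material
22 | 1‑bromo‑2‑chloro‑4‑(methoxymethoxy)benzene | COCOc1ccc(Br)c(Cl)c1 | intermediate
23 | 2‑[2‑chloro‑4‑(methoxymethoxy)phenyl]‑4,4,5,5‑tetramethyl‑1,3,2‑dioxaborolane | COCOc1ccc(B2OC(C)(C)C(C)(C)O2)c(Cl)c1 | intermediate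
24 | (1R,3S,6R,10R)‑8‑[2‑chloro‑4‑(methoxymethoxy)phenyl]‑9‑(ArA)‑2,2,6‑trimethyl‑7‑oxatricyclo[4.3.1.0^{3,10}]dec‑8‑ene | COCOc1ccc(c(Cl)c1)C1=C(c4cc(CC=C(C)C)c(OCOC)cc4OCOCC[Si](C)(C)C)[C@@H]2[C@H]3[C@H](CC[C@@]3(C)O1)C2(C)C | intermediate
25 | 2‑{(1R,3S,6R,10R)‑8‑[2‑chloro‑4‑(methoxymethoxy)phenyl]‑2,2,6‑trimethyl‑7‑oxatricyclo[4.3.1.0^{3,10}]dec‑8‑en‑9‑yl}‑5‑(methoxymethoxy)‑4‑(3‑methylbut‑2‑en‑1‑yl)phenol | COCOc1ccc(c(Cl)c1)C1=C(c4cc(CC=C(C)C)c(OCOC)cc4O)[C@@H]2[C@H]3[C@H](CC[C@@]3(C)O1)C2(C)C | intermediate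
26 | bis(methoxymethyl) ether of the target | CC(C)=CCc1cc2c(cc1OCOC)Oc1cc(OCOC)ccc1C1=C2[C@@H]2[C@H]3[C@H](CC[C@@]3(C)O1)C2(C)C | intermediate
27 | CNP0185814.1 | CC(C)=CCc1cc2c(cc1O)Oc1cc(O)ccc1C1=C2[C@@H]2[C@H]3[C@H](CC[C@@]3(C)O1)C2(C)C | target

## Step count and risks

Total steps: 20. Longest linear sequence: 13 (steps 1–5, 11–14, 17–20; the ring A branch, steps 6–14 and 17–20, is equally long). The ring B branch (steps 15–16) joins at step 17.

**Step 5 (ketone–ketone aldol; the equilibrium may not favour the ketol, and intermolecular aldols compete).** The fallback sets out from 4 and comes back at 6. Protect the methyl ketone of 4 (ethylene glycol, pyridinium p‑toluenesulfonate, benzene, reflux) as 2‑{2‑[(1S,3R)‑3‑hydroxy‑2,2‑dimethylcyclobutyl]ethyl}‑2‑methyl‑1,3‑dioxolane F1. Oxidise with Dess–Martin periodinane to (3S)‑2,2‑dimethyl‑3‑[2‑(2‑methyl‑1,3‑dioxolan‑2‑yl)ethyl]cyclobutan‑1‑one F2. Brominate its only enolisable position (LiN(SiMe3)2, THF, −78 °C, then N‑bromosuccinimide) to (3R)‑4‑bromo‑2,2‑dimethyl‑3‑[2‑(2‑methyl‑1,3‑dioxolan‑2‑yl)ethyl]cyclobutan‑1‑one F3. Unmask the ketone (pyridinium p‑toluenesulfonate, acetone/water) to (3R)‑4‑bromo‑2,2‑dimethyl‑3‑(3‑oxobutyl)cyclobutan‑1‑one F4. Treat F4 with SmI2 in THF at −78 °C: the samarium enolate forms only at the cyclobutanone α‑carbon and closes the ring irreversibly through a chelated Reformatsky‑type aldol, giving 6 with the OH syn to the carbonyl.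

**Step 12 (E1cB elimination to a crowded tetrasubstituted alkene, followed by its reduction in step 13).** The fallback sets out from 14 and comes back at 18. Run the aldol as in step 12 but trap lithium aldolate 15 with methyl chlorooxoacetate instead of acetic anhydride, giving methyl (1R,3S,6R,10S)‑9‑(ArA)‑2,2,6‑trimethyl‑8‑oxo‑7‑oxatricyclo[4.3.1.0^{3,10}]decan‑1‑yl oxalate F5. Heat F5 with Bu3SnH and AIBN in toluene at 110 °C: radical deoxygenation gives the tertiary cyclobutyl radical, which takes a hydrogen atom on the convex face and delivers 18 directly, so no alkene has to be formed or reduced.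

**Step 17 (hindered Suzuki coupling of a sensitive ketene acetal triflate).** The fallback sets out from 18 and 22 and comes back at 24. Bromine–lithium exchange on 22 (n‑BuLi, THF, −78 °C) gives [2‑chloro‑4‑(methoxymethoxy)phenyl]lithium F6. Transmetalation with anhydrous CeCl3 gives dichloro[2‑chloro‑4‑(methoxymethoxy)phenyl]cerium F7, which adds once to the lactone carbonyl of 18 without enolising it. The product is (1S,3S,6R,10R)‑8‑[2‑chloro‑4‑(methoxymethoxy)phenyl]‑9‑(ArA)‑2,2,6‑trimethyl‑7‑oxatricyclo[4.3.1.0^{3,10}]decan‑8‑ol F8. Pyridinium p‑toluenesulfonate in toluene over 4 Å sieves dehydrates F8 to the conjugated enol ether 24.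

## Further compounds

F1 | step 5 | 2‑{2‑[(1S,3R)‑3‑hydroxy‑2,2‑dimethylcyclobutyl]ethyl}‑2‑methyl‑1,3‑dioxolane | CC1(CC[C@H]2C[C@@H](O)C2(C)C)OCCO1
F2 | step 5 | (3S)‑2,2‑dimethyl‑3‑[2‑(2‑methyl‑1,3‑dioxolan‑2‑yl)ethyl]cyclobutan‑1‑one | CC1(CC[C@H]2CC(=O)C2(C)C)OCCO1
F3 | step 5 | (3R)‑4‑bromo‑2,2‑dimethyl‑3‑[2‑(2‑methyl‑1,3‑dioxolan‑2‑yl)ethyl]cyclobutan‑1‑one (C4 epimers) | CC1(CC[C@H]2C(Br)C(=O)C2(C)C)OCCO1
F4 | step 5 | (3R)‑4‑bromo‑2,2‑dimethyl‑3‑(3‑oxobutyl)cyclobutan‑1‑one (C4 epimers) | CC(=O)CC[C@H]1C(Br)C(=O)C1(C)C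
F5 | step 12 | methyl (1R,3S,6R,10S)‑9‑(ArA)‑2,2,6‑trimethyl‑8‑oxo‑7‑oxatricyclo[4.3.1.0^{3,10}]decan‑1‑yl oxalate (C9 epimers) | O=C1C(c4cc(CC=C(C)C)c(OCOC)cc4OCOCC[Si](C)(C)C)[C@]2(OC(=O)C(=O)OC)[C@H]3[C@H](CC[C@@]3(C)O1)C2(C)C
F6 | step 17 | [2‑chloro‑4‑(methoxymethoxy)phenyl]lithium | COCOc1ccc([Li])c(Cl)c1
F7 | step 17 | dichloro[2‑chloro‑4‑(methoxymethoxy)phenyl]cerium | COCOc1ccc([Ce](Cl)Cl)c(Cl)c1
F8 | step 17 | (1S,3S,6R,10R)‑8‑[2‑chloro‑4‑(methoxymethoxy)phenyl]‑9‑(ArA)‑2,2,6‑trimethyl‑7‑oxatricyclo[4.3.1.0^{3,10}]decan‑8‑ol (C8, C9 epimers) | COCOc1ccc(c(Cl)c1)C1(O)C(c4cc(CC=C(C)C)c(OCOC)cc4OCOCC[Si](C)(C)C)[C@@H]2[C@H]3[C@H](CC[C@@]3(C)O1)C2(C)C
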